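Each of our two vessels holds the same stock of E, and what we want from each is how much of it ends up on every chain begun.

| setting | eta | gamma |
|---|---|---|
| E | 0.50 M | 0.50 M |
| J | 5.00 mM | 5.00 mM |
| G | 10.0 mM | 10.0 mM |
| L | 50 mM | 12 mM |
| time | 80 s | 80 s |

    E + L → Z + Q (k1 = 0.28 M⁻¹ s⁻¹)
    E + Z → Q + Z, rate k2*[Z]*[E] (k2 = 0.48 M⁻¹ s⁻¹)
    Z + J → Z.J (k3 = 16 M⁻¹ s⁻¹)
    G + E → G.E (k4 = 2.9 M⁻¹ s⁻¹)

- which of the two ends with the longer chains by the average number of monomer units in a chain (chains begun, living or dead) ("neither" if they lie within 10%) (eta / gamma / neither)
- average number of monomer units in a chain (chains begun, living or dead) at the end, eta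
- average number of monomer units in a chain (chains begun, living or dead) at the end, gamma

- the average divides the monomer in chains by the number of chains begun, living and dead together
- run time (eta): 80 s

In eta G lasts with a half-life of 0.48 s against E, and gamma holds the same charges of E and G; that is far shorter than the run of 80 s, so we take 10.0 mM of E away and keep 0.490 M free to grow. L starts chains with a half-life of 4.95 s at the charged E, again far shorter than the run, so we count each L as a chain begun. J ends one living end each, and in eta an end meets J with a half-life of 8.7 s, far shorter than the run; gamma holds the same 5.00 mM of J, so we take the surviving ends as L minus J: 7.00 mM in gamma and 45.0 mM in eta.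

With the ends steady, E falls pseudo-first-order. One over k2 times the surviving ends is the growth time, 298 s in gamma and 46.3 s in eta. It marks a crossing. In gamma the run is shorter than the growth time, so we expect time to hold the length down, whereas in eta the run is longer, so we expect the supply of E to do so.

We reckon the length in two ways. The straight way keeps the starting rate for the whole run and gives 11.0 for gamma and 16.9 for eta. The curved way multiplies the ceiling, free E per chain begun, by one minus exp(−run/growth time), and gives 9.62 for gamma and 8.06 for eta. In gamma the straight way stands 14.0% above the curve. In eta they part, and the straight way is the one that cheats: it puts 0.847 M of E into chains, more than the 0.490 M free. We commit to the curve, with gamma longer by 19.4%, outside the 10% margin.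

The forecast chose gamma, as we do, with 8 for eta and 10 for gamma, the latter more than our 9.62, its ground being that eta “spreads it over about four times as many chains”. The simulation gives 7.96 for eta and 9.99 for gamma, so gamma ends with the longer chains.

Gamma ran for 0.268 of its growth time. The neighbouring flask is gamma with L raised to 0.048 M. Its surviving ends are 43.0 mM, so its growth time is 48.4 s, shorter than the run, which puts it on eta's side of the crossing. Its ceiling is 10.2, and the curve gives 8.25. That flask ends with 20.2% of its E left and a length of 8.14.

The rate constants are those of an exercise; the result is computed.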